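**Plan**
1. Cuts, in retrosynthetic order:
   - pyran O1–C2 and C4–C4a, made by annulating an enal onto the C8a phenol and the neighbouring C4a–H
   - indole N1–C2 in both indoles, each with one carbon put back between N and that CH
   - the biaryl bonds from chromene C5 and C8 to the two indole C3 atoms
   - the C7–O bond of the methoxy group
2. Enabling feature: both heteroaryl groups are indoles bound through C3 and unsubstituted at C2. Each pyrrole ring (N1, C2, C3, C3a, C7a) is therefore the pyridine ring of a quinolin-4-yl group (N1, C2, C3, C4, C4a, C8a) lacking its C2. Quinoline C4 maps onto indole C3 and quinoline C3 onto indole C2.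
3. Forward order: the benzene ring is bought as a dibromohydroquinone and gains its third oxygen by ortho-metalation. Two 2-methylquinolin-4-yl rings are coupled on and N-oxidised, and both pyridine rings are contracted to pyrroles in one light/acid operation. The pyran ring is closed after that, and the N-acetyl groups left by the contraction come off last.
4. Stereochemistry: the target has no stereocentre and no fixed axis, so nothing has to be controlled.

Key step: step 7

Remark: the aryl–quinoline axes of the teraryl intermediates are hindered and may show slowly exchanging rotamers. They are not stereo-elements of the target, so no axial descriptors are written.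

**Step 1**
Reactants: 1 2,5-dibromobenzene-1,4-diol (2,5-dibromohydroquinone); 2 benzyl bromide
Product: 3 1,4-bis(benzyloxy)-2,5-dibromobenzene
Conditions: BnBr (2.3 equiv), K2CO3, DMF, 60 °C, N2
Reagents that add atoms: benzyl bromide 2, BrCc1ccccc1
Why: Twofold Williamson ether synthesis on an acidic, unhindered hydroquinone; benzyl is chosen because it should survive amide base, hot aqueous phosphate, peracid, near-UV light and brief TFA and then leave under neutral hydrogenolysis.

**Step 2**
Reactants: 3 1,4-bis(benzyloxy)-2,5-dibromobenzene
Product: 5 3,6-bis(benzyloxy)-2,5-dibromophenol, via lithium aryltriisopropoxyborate 4 (not isolated)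
Conditions: B(OiPr)3, then LiN(iPr)2 (1.1 equiv, added last), THF, −78 °C to 0 °C; then AcOH, 30% aq H2O2, 0 °C to rt
Reagents that add atoms: hydrogen peroxide, OO (phenol oxygen of 5); triisopropyl borate, CC(C)OB(OC(C)C)OC(C)C (atoms held only in 4); lithium diisopropylamide, [Li+].CC(C)[N-]C(C)C (lithium cation of 4 only)
Why: Directed ortho-metalation with in situ borate trapping followed by boronate oxidation: the two ring C–H bonds of 3 are equivalent and each lies between Br and OBn (the acidified 2-position of a 3-bromoanisole), so one equivalent of amide base gives a single aryllithium, which the borate already present captures before LiBr loss to an aryne or a halogen dance can start, and peroxide then moves the aryl group from boron to oxygen.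

**Step 3**
Reactants: 5 3,6-bis(benzyloxy)-2,5-dibromophenol
Product: 6 1,4-bis(benzyloxy)-2,5-dibromo-3-methoxybenzene
Conditions: MeI, K2CO3, DMF, rt to 40 °C
Reagents that add atoms: iodomethane, CI
Why: Williamson O-methylation of the only free hydroxyl group, which fixes the future C7 methoxy group between a bromine-bearing carbon and a benzyloxy-bearing carbon.

**Step 4**
Reactants: 7 4-chloro-2-methylquinoline
Product: 8 2-methyl-4-(4,4,5,5-tetramethyl-1,3,2-dioxaborolan-2-yl)quinoline
Conditions: B2pin2, Pd2(dba)3 (cat.), XPhos, KOAc, 1,4-dioxane, 100 °C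
Reagents that add atoms: bis(pinacolato)diboron, CC1(C)OB(OC1(C)C)B1OC(C)(C)C(C)(C)O1
Why: Miyaura borylation: the C4–Cl bond of a quinoline is activated towards oxidative addition to zerovalent palladium by the ring nitrogen, and a 4-quinolyl boronate, unlike a 2-azinyl one, is stable enough to isolate.

**Step 5**
Reactants: 6 1,4-bis(benzyloxy)-2,5-dibromo-3-methoxybenzene; 8 2-methyl-4-(pinacolboryl)quinoline (2.6 equiv)
Product: 9 4,4'-[2,5-bis(benzyloxy)-3-methoxy-1,4-phenylene]bis(2-methylquinoline)
Conditions: Pd(OAc)2 (cat.), SPhos, K3PO4, PhMe/H2O, 100 °C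
Reagents that add atoms: none
Why: Twofold Suzuki–Miyaura coupling in which boron is placed on the quinoline, because a boronate on the carbon flanked by OMe and OBn would protodeboronate readily, and in which the Pd(OAc)2/SPhos catalyst is the established answer to electron-rich, di-ortho-substituted aryl bromides.

**Step 6**
Reactants: 9 4,4'-[2,5-bis(benzyloxy)-3-methoxy-1,4-phenylene]bis(2-methylquinoline)
Product: 10 4,4'-[2,5-bis(benzyloxy)-3-methoxy-1,4-phenylene]bis(2-methylquinoline 1-oxide)
Conditions: mCPBA (2.4 equiv), CH2Cl2, 0 °C to rt; aq NaHCO3 wash; azeotropic drying (PhMe)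
Reagents that add atoms: 3-chloroperoxybenzoic acid, OOC(=O)c1cccc(Cl)c1
Why: Peracid N-oxidation of an azine: the two quinoline nitrogens are the only nucleophilic lone pairs in 9, and aryl ethers and benzyl ethers are inert to mCPBA at this temperature.

**Step 7**
Reactants: 10 4,4'-[2,5-bis(benzyloxy)-3-methoxy-1,4-phenylene]bis(2-methylquinoline 1-oxide)
Product: 12 1,4-bis(benzyloxy)-2-methoxy-3,6-bis(1-acetylindol-3-yl)benzene, via bis(3,1-benzoxazepine) 11 (not isolated)
Conditions: hν (390 nm LEDs), dry degassed PhMe (0.01 M), rt; then TFA, rt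
Reagents that add atoms: none
Why: Light at 390 nm excites each quinoline N-oxide, whose oxygen closes onto C2 (oxaziridine-type isomer), shifts to the C2–C3 edge and, by 6π electrocyclic opening of that oxirane, expands the pyridine ring to the 2-methyl-3,1-benzoxazepine ring of 11, which is transparent at this wavelength and therefore accumulates. TFA protonates the cyclic enol imidate, nitrogen bonds to the former quinoline C3 while that carbon gives up its oxygen (directly, or by way of ring opening with adventitious water and cyclodehydration), and former C2 with its methyl group is left outside the ring as the N-acetyl carbonyl, so that 10, 11 and 12 are isomers. The closest known reaction type is the photochemical single-carbon deletion of 2-alkyl- and 4-aryl-substituted quinoline N-oxides to N-acylindoles, used here on two independent chromophores of one molecule. Each of the two pyrrole rings closes by 5-exo-trig addition of nitrogen to the oxygen-activated former C3, which creates indole N1–C2 and turns the aryl-bearing quinoline C4 into indole C3. No stereocentre is formed, and the hindered aryl–quinoline axes lose most of their barrier when the six-membered rings become five-membered. The step needs contraction rather than oxygen shift to a 2-quinolone, deoxygenation, benzylic oxidation or capture of former C3 by a neighbouring oxygen: the 2-methyl group removes the C2–H that the quinolone path uses, dry toluene favours the benzoxazepine, each N–O group lies para to the biaryl bond and cannot reach an OCH2Ph hydrogen, the benzyl ethers keep the flanking phenol oxygens from forming benzofurans, and the light-sensitive 2H-chromene is not yet present.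

**Step 8**
Reactants: 12 1,4-bis(benzyloxy)-2-methoxy-3,6-bis(1-acetylindol-3-yl)benzene
Product: 13 2,5-bis(1-acetylindol-3-yl)-3-methoxybenzene-1,4-diol
Conditions: H2 (1 atm), 10% Pd/C, EtOAc/EtOH, rt; filtration and handling under Ar
Reagents that add atoms: none
Why: Catalytic hydrogenolysis of aryl benzyl ethers under neutral conditions, which should leave the aromatic C2=C3 bond of the 3-aryl-N-acetylindoles and the acetyl groups untouched; the electron-withdrawing N-acetyl groups also make hydroquinone 13 less prone to air oxidation than its N–H analogue.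

**Step 9**
Reactants: 13 2,5-bis(1-acetylindol-3-yl)-3-methoxybenzene-1,4-diol; 14 3-methylbut-2-enal
Product: 17 5,8-bis(1-acetylindol-3-yl)-7-methoxy-2,2-dimethyl-2H-chromen-6-ol, via benzodioxaborin 15 (not isolated), via ortho-quinone methide 16 (not isolated)
Conditions: 3-methylbut-2-enal (3 equiv), PhB(OH)2 (1 equiv), AcOH, PhMe, reflux (water separator), Ar
Reagents that add atoms: 3-methylbut-2-enal 14, CC(C)=CC=O; phenylboronic acid, OB(O)c1ccccc1 (atoms held only in 15 and released again)
Why: Boronic-acid-templated chromenylation of a phenol with an enal: PhB(OH)2 ties the C1 phenol oxygen and the aldehyde together, C–C bond formation at the only unsubstituted ring carbon (ortho to that OH and para to OMe, hence resorcinol-like in nucleophilicity) gives 15, thermal loss of the boron unit gives 16 and oxa-6π electrocyclisation closes the pyran, while the other OH has no free ortho position and the N-acetyl groups keep indole N–H and C2 away from the enal.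

**Step 10**
Reactants: 17 5,8-bis(1-acetylindol-3-yl)-7-methoxy-2,2-dimethyl-2H-chromen-6-ol
Product: 18 kumbicin C, 5,8-di(1H-indol-3-yl)-7-methoxy-2,2-dimethyl-2H-chromen-6-ol
Conditions: K2CO3, MeOH/THF, rt, Ar; then aq NH4Cl
Reagents that add atoms: none
Why: Base-catalysed methanolysis of N-acylindoles, which are activated amides because the nitrogen lone pair belongs to the aromatic sextet, so that both acetyl groups should leave at room temperature without touching the chromene, the aryl methyl ether or the phenol.

**Compound list**
1 | 2,5-dibromobenzene-1,4-diol (2,5-dibromohydroquinone) | Oc1cc(Br)c(O)cc1Br | starting material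
2 | benzyl bromide | BrCc1ccccc1 | starting material
3 | 1,4-bis(benzyloxy)-2,5-dibromobenzene | Brc1cc(OCc2ccccc2)c(Br)cc1OCc1ccccc1 | intermediate
4 | lithium [2,5-bis(benzyloxy)-3,6-dibromophenyl]tri(propan-2-yloxy)borate | [Li+].CC(C)O[B-](OC(C)C)(OC(C)C)c1c(OCc2ccccc2)c(Br)cc(OCc2ccccc2)c1Br | intermediate (not isolated)
5 | 3,6-bis(benzyloxy)-2,5-dibromophenol | Oc1c(OCc2ccccc2)c(Br)cc(OCc2ccccc2)c1Br | intermediate
6 | 1,4-bis(benzyloxy)-2,5-dibromo-3-methoxybenzene | COc1c(OCc2ccccc2)c(Br)cc(OCc2ccccc2)c1Br | intermediate
7 | 4-chloro-2-methylquinoline | Cc1cc(Cl)c2ccccc2n1 | starting material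
8 | 2-methyl-4-(4,4,5,5-tetramethyl-1,3,2-dioxaborolan-2-yl)quinoline | Cc1cc(B2OC(C)(C)C(C)(C)O2)c2ccccc2n1 | intermediate
9 | 4,4'-[2,5-bis(benzyloxy)-3-methoxy-1,4-phenylene]bis(2-methylquinoline) | COc1c(OCc2ccccc2)c(-c2cc(C)nc3ccccc23)cc(OCc2ccccc2)c1-c1cc(C)nc2ccccc12 | intermediate
10 | 4,4'-[2,5-bis(benzyloxy)-3-methoxy-1,4-phenylene]bis(2-methylquinoline 1-oxide) | COc1c(OCc2ccccc2)c(-c2cc(C)[n+]([O-])c3ccccc23)cc(OCc2ccccc2)c1-c1cc(C)[n+]([O-])c2ccccc12 | intermediate
11 | 5,5'-[2,5-bis(benzyloxy)-3-methoxy-1,4-phenylene]bis(2-methyl-3,1-benzoxazepine) | COc1c(OCc2ccccc2)c(C2=COC(C)=Nc3ccccc23)cc(OCc2ccccc2)c1C1=COC(C)=Nc2ccccc12 | intermediate (not isolated)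
12 | 1,4-bis(benzyloxy)-2-methoxy-3,6-bis(1-acetylindol-3-yl)benzene | COc1c(OCc2ccccc2)c(-c2cn(C(C)=O)c3ccccc23)cc(OCc2ccccc2)c1-c1cn(C(C)=O)c2ccccc12 | intermediate
13 | 2,5-bis(1-acetylindol-3-yl)-3-methoxybenzene-1,4-diol | COc1c(O)c(-c2cn(C(C)=O)c3ccccc23)cc(O)c1-c1cn(C(C)=O)c2ccccc12 | intermediate
14 | 3-methylbut-2-enal | CC(C)=CC=O | starting material
15 | (±)-5,8-bis(1-acetylindol-3-yl)-7-methoxy-4-(2-methylprop-1-enyl)-2-phenyl-4H-1,3,2-benzodioxaborin-6-ol (the C4 centre is lost again in 16) | COc1c(O)c(-c2cn(C(C)=O)c3ccccc23)c2c(c1-c1cn(C(C)=O)c3ccccc13)OB(c1ccccc1)OC2C=C(C)C | intermediate (not isolated)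
16 | (6Z)-2,5-bis(1-acetylindol-3-yl)-4-hydroxy-3-methoxy-6-(3-methylbut-2-enylidene)cyclohexa-2,4-dien-1-one | COC1=C(c2cn(C(C)=O)c3ccccc23)C(=O)/C(=C\C=C(C)C)C(c2cn(C(C)=O)c3ccccc23)=C1O | intermediate (not isolated)
17 | 5,8-bis(1-acetylindol-3-yl)-7-methoxy-2,2-dimethyl-2H-chromen-6-ol (N,N'-diacetylkumbicin C) | COc1c(O)c(-c2cn(C(C)=O)c3ccccc23)c2c(c1-c1cn(C(C)=O)c3ccccc13)OC(C)(C)C=C2 | intermediate
18 | kumbicin C, 5,8-di(1H-indol-3-yl)-7-methoxy-2,2-dimethyl-2H-chromen-6-ol | COc1c(O)c(-c2c[nH]c3ccccc23)c2c(c1-c1c[nH]c3ccccc13)OC(C)(C)C=C2 | target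

**Step count**
Total steps: 10. Longest linear sequence: 9 (steps 1–3 and 5–10); step 4 is the side branch.

**Steps most likely to fail**

Step 7. Electron transfer from the trialkoxybenzene core to the excited N-oxide may drain the excited state and divert it towards deoxygenation. Two independent events are needed, so incomplete conversion of the second chromophore would leave mixtures that are hard to separate.
- The fallback sets out from 6 and comes back at 12. It installs the indoles directly instead of editing quinolines.
- Suzuki–Miyaura coupling of 6 with commercial tert-butyl 3-(4,4,5,5-tetramethyl-1,3,2-dioxaborolan-2-yl)indole-1-carboxylate (Pd(OAc)2, SPhos, K3PO4, PhMe/H2O) should give the bis(N-Boc-indole) F1.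
- TFA in CH2Cl2 should remove both carbamates to give the bis(N–H indole) F2.
- Ac2O, DMAP and Et3N in CH2Cl2 should N-acetylate both indoles to give 12.

Step 9. Carbon–carbon bond formation at the ring position crowded by the neighbouring indolyl group may be slow. That leaves time for air oxidation of the hydroquinone to the quinone and for self-condensation of the enal at reflux.
- The fallback sets out from 13 and comes back at 17. It replaces the intermolecular C-alkylation by an intramolecular sigmatropic delivery.
- O-alkylation with 3-chloro-3-methylbut-1-yne (K2CO3, KI cat., acetone, reflux) should occur at the less hindered hydroxyl group, which is flanked by H and indolyl rather than by OMe and indolyl. This should give the aryl 1,1-dimethylpropargyl ether F3.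
- Heating F3 in xylene at 140 °C should trigger aromatic Claisen rearrangement, 1,5-hydrogen shift to 16 and electrocyclisation to 17.

Step 5. The coupling may stall after the first, less hindered C–Br bond has reacted. Protodeboronation of 8 and binding of palladium by quinoline nitrogen could then outrun the slow reaction at the carbon flanked by OMe and OBn.
- The fallback sets out from 6 and 7 and comes back at 9. The roles of the partners are reversed in a Negishi coupling, which also makes step 4 unnecessary.
- Twofold bromine–lithium exchange on 6 (t-BuLi, 4.2 equiv, THF, −78 °C) should give the dilithioarene F4.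
- ZnCl2 should convert F4 at once to the bis(arylzinc chloride) F5.
- Coupling of F5 with 7 (Pd2(dba)3, RuPhos, THF, 70 °C) under anhydrous conditions, in which a 2,6-dialkoxyaryl metal species is not protonated, should give 9.

**Further compounds**
F1 | step 7 | di-tert-butyl 3,3'-[2,5-bis(benzyloxy)-3-methoxy-1,4-phenylene]bis(indole-1-carboxylate) | COc1c(OCc2ccccc2)c(-c2cn(C(=O)OC(C)(C)C)c3ccccc23)cc(OCc2ccccc2)c1-c1cn(C(=O)OC(C)(C)C)c2ccccc12
F2 | step 7 | 3,3'-[2,5-bis(benzyloxy)-3-methoxy-1,4-phenylene]bis(1H-indole) | COc1c(OCc2ccccc2)c(-c2c[nH]c3ccccc23)cc(OCc2ccccc2)c1-c1c[nH]c2ccccc12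
F3 | step 9 | 3,6-bis(1-acetylindol-3-yl)-2-methoxy-4-[(2-methylbut-3-yn-2-yl)oxy]phenol | COc1c(O)c(-c2cn(C(C)=O)c3ccccc23)cc(OC(C)(C)C#C)c1-c1cn(C(C)=O)c2ccccc12
F4 | step 5 | [2,5-bis(benzyloxy)-3-methoxy-1,4-phenylene]dilithium | COc1c(OCc2ccccc2)c([Li])cc(OCc2ccccc2)c1[Li]
F5 | step 5 | [2,5-bis(benzyloxy)-3-methoxy-1,4-phenylene]bis(chlorozinc) | COc1c(OCc2ccccc2)c([Zn]Cl)cc(OCc2ccccc2)c1[Zn]Cl
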